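**Plan**

- Target: (5R,6S,6'R)-5,6-epoxy-5,6-dihydro-β,ε-carotene (carotenoid numbering throughout). Cuts: C11=C12 (Wittig), C11'=C12' (Wittig on the C10 dialdehyde), C7=C8 (Horner–Wadsworth–Emmons) and, inside the epoxy end group, ring bonds C1–C2 and C5–C6 together with the oxirane bond C6–O.
- Enabling feature: in the 7-oxabicyclo[4.1.0]heptane end group, C5 with its oxygen, its methyl and the C2–C4 methylenes is a ring-opened 1-methylcyclobutanol. C6 (α to C7) and the gem-dimethyl C1 are the α- and β-carbons of a 2-chloro-3-methylbut-2-enoate. Strain-release ring opening, radical addition, aldol addition and Darzens closure can therefore build the ring, the quaternary C1 and the epoxide in one flask.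
- Forward order: chiral chloro enoate 5 (2 steps) → annulation to epoxy ester 9 → epoxy C10 aldehyde 11 → epoxy C15 aldehyde 15. Separately, (R)-α-ionone → ε-C15 phosphonium salt 18 → C25 aldehyde 20 → C25 phosphonium salt 22. The last step joins 22 and 15.
- Stereochemistry: C6' is bought with (R)-α-ionone. C5 and C6 are cis by the ring fusion, and their absolute sense comes from the (+)-8-phenylmenthyl ester in the annulation. The chain double bonds are E from stabilised olefinations and thermal equilibration.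

Key step: step 3

Remark: (R)-α-ionone 16 is assumed to be purchasable in enantiopure (natural) grade, so C6' is carried through as bought; "(+)-8-phenylmenthyl" stands for (1S,2R,5S)-5-methyl-2-(2-phenylpropan-2-yl)cyclohexyl.

**Route**

Step 1
Reactants: 1 triethyl 2-chloro-2-phosphonoacetate; 2 (+)-8-phenylmenthol
Product: 3 (+)-8-phenylmenthyl 2-chloro-2-(diethoxyphosphoryl)acetate (both epimers at the CHCl carbon)
Conditions: DMAP (0.3 equiv), toluene, reflux, EtOH distilled off
Reagents that add atoms: none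
Why: DMAP-catalysed transesterification of a phosphonoacetate (ketene-type acyl transfer) should load the hindered secondary alcohol once ethanol is removed, and the CHCl centre forms as both epimers without consequence because it becomes sp2 in step 2.

Step 2
Reactants: 3 (+)-8-phenylmenthyl 2-chloro-2-(diethoxyphosphoryl)acetate; 4 acetone
Product: 5 (+)-8-phenylmenthyl 2-chloro-3-methylbut-2-enoate
Conditions: NaH, THF, 0 °C; then 4 (5 equiv), 0 °C → rt
Reagents that add atoms: none
Why: Horner–Wadsworth–Emmons olefination of the chloro phosphonate carbanion with a ketone should give the tetrasubstituted α-chloro enoate, and no alkene geometry arises because both β-substituents are methyl.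

Step 3
Reactants: 5 (+)-8-phenylmenthyl 2-chloro-3-methylbut-2-enoate; 6 1-methylcyclobutan-1-ol
Product: 9 (+)-8-phenylmenthyl (1S,6R)-2,2,6-trimethyl-7-oxabicyclo[4.1.0]heptane-1-carboxylate, via chloro keto ester 7 (not isolated), via chlorohydrin 8 (not isolated)
Conditions: 6 (3 equiv), CeCl3 (10 mol %), n-Bu4NCl (20 mol %), 9,10-diphenylanthracene (10 mol %), MeCN, 400 nm LED, 25 °C; then solvent switch to THF, t-BuOK (excess), −40 → 0 °C, same flask
Reagents that add atoms: none
Why: Proposed new method: the cerium alkoxide of 6 is cleaved by ligand-to-metal charge transfer to the 1-methylcyclobutyloxy radical, whose β-scission (release of about 26 kcal/mol of ring strain) gives the 4-oxopentyl radical; this adds to the β-carbon of 5 (bond C1–C2, quaternary gem-dimethyl carbon), the α-chloro ester radical is reduced by excited 9,10-diphenylanthracene (which then returns trivalent cerium to tetravalent cerium) to the chloro enolate of 7, and this closes onto the methyl ketone (bond C5–C6) and expels chloride, with t-BuOK afterwards driving any protonated 7 through the same Darzens closure. The closest known reaction types are the cerium-photocatalysed formal cycloaddition (two-carbon ring expansion) of cycloalkanols with electron-poor alkenes and the Darzens reaction of 8-phenylmenthyl chloroacetate with ketones, and what is new is a β,β-disubstituted α-chloro acceptor that makes the sequence end in an epoxide. The cyclohexane ring closes by 6-(enolexo)-exo-trig aldol addition and the oxirane by 3-exo-tet displacement. The cis relation of the C5–O and C6–O bonds is fixed because only the chlorohydrin with trans-diaxial O and Cl can close while the other reverts by retro-aldol, and the absolute sense is set by the auxiliary, whose phenyl ring stacks over one face of the potassium enolate (chloride syn to the enolate oxygen) so that the ketone is expected to bond to the open face and give the (1S,6R) epoxide. The step needs β-regioselective radical addition, secured by the stabilised α-chloro ester radical that forms only in that sense and by an excess of 6, and facial selectivity, secured by the auxiliary and backed by chromatographic separation of the two diastereomeric epoxy esters.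

Step 4
Reactants: 9 (+)-8-phenylmenthyl (1S,6R)-2,2,6-trimethyl-7-oxabicyclo[4.1.0]heptane-1-carboxylate
Product: 10 [(1R,6R)-2,2,6-trimethyl-7-oxabicyclo[4.1.0]heptan-1-yl]methanol
Conditions: LiAlH4, Et2O, 0 °C → rt; aqueous work-up
Reagents that add atoms: none
Why: Hydride reduction of the ester should release the neopentyl-type epoxy alcohol and the recoverable auxiliary 2, the fully substituted oxirane being too hindered for hydride opening, and no stereocenter is touched.

Step 5
Reactants: 10 [(1R,6R)-2,2,6-trimethyl-7-oxabicyclo[4.1.0]heptan-1-yl]methanol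
Product: 11 (1S,6R)-2,2,6-trimethyl-7-oxabicyclo[4.1.0]heptane-1-carbaldehyde
Conditions: (n-Pr4N)RuO4 (5 mol %), N-methylmorpholine N-oxide, 4 Å sieves, CH2Cl2, rt
Reagents that add atoms: none
Why: Ley–Griffith oxidation under neutral conditions should give the non-enolisable epoxy aldehyde without acid-induced opening of the oxirane.

Step 6
Reactants: 11 (1S,6R)-2,2,6-trimethyl-7-oxabicyclo[4.1.0]heptane-1-carbaldehyde; 12 ethyl (2E)-4-(diethoxyphosphoryl)-3-methylbut-2-enoate
Product: 13 ethyl (2E,4E)-3-methyl-5-[(1S,6R)-2,2,6-trimethyl-7-oxabicyclo[4.1.0]heptan-1-yl]penta-2,4-dienoate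
Conditions: 12, n-BuLi, THF/DMPU, −78 °C; then 11, −78 °C → rt
Reagents that add atoms: none
Why: Horner–Wadsworth–Emmons olefination with the C5 phosphonate should add C8–C11 in one step, the stabilised carbanion giving the 7E double bond and mainly the 9E isomer, with the 9Z isomer removed by chromatography.

Step 7
Reactants: 13 ethyl (2E,4E)-3-methyl-5-[(1S,6R)-2,2,6-trimethyl-7-oxabicyclo[4.1.0]heptan-1-yl]penta-2,4-dienoate
Product: 14 (2E,4E)-3-methyl-5-[(1S,6R)-2,2,6-trimethyl-7-oxabicyclo[4.1.0]heptan-1-yl]penta-2,4-dien-1-ol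
Conditions: i-Bu2AlH, CH2Cl2, −78 °C; Rochelle salt work-up
Reagents that add atoms: none
Why: Low-temperature 1,2-reduction of the dienoate with i-Bu2AlH should give the allylic alcohol while the vinyl oxirane is left intact.

Step 8
Reactants: 14 (2E,4E)-3-methyl-5-[(1S,6R)-2,2,6-trimethyl-7-oxabicyclo[4.1.0]heptan-1-yl]penta-2,4-dien-1-ol
Product: 15 (2E,4E)-3-methyl-5-[(1S,6R)-2,2,6-trimethyl-7-oxabicyclo[4.1.0]heptan-1-yl]penta-2,4-dienal
Conditions: MnO2, CH2Cl2, rt
Reagents that add atoms: none
Why: Allylic oxidation with MnO2 is neutral and selective for the dienylic alcohol and should keep the 9E geometry.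

Step 9
Reactants: 16 (R)-α-ionone
Product: 17 (1E)-3-methyl-1-[(1R)-2,6,6-trimethylcyclohex-2-en-1-yl]penta-1,4-dien-3-ol (both epimers at C3)
Conditions: CH2=CHMgBr, THF, 0 °C; then H2O
Reagents that add atoms: vinylmagnesium bromide, C=C[Mg]Br
Why: 1,2-Addition of the vinyl Grignard reagent to the enone carbonyl should outrun γ-deprotonation at 0 °C, and the new carbinol centre forms as both epimers and is erased in step 10.

Step 10
Reactants: 17 (1E)-3-methyl-1-[(1R)-2,6,6-trimethylcyclohex-2-en-1-yl]penta-1,4-dien-3-ol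
Product: 18 [(2E,4E)-3-methyl-5-[(1R)-2,6,6-trimethylcyclohex-2-en-1-yl]penta-2,4-dien-1-yl]triphenylphosphonium bromide
Conditions: PPh3·HBr, MeOH, rt
Reagents that add atoms: triphenylphosphine hydrobromide, [PH+](c1ccccc1)(c1ccccc1)c1ccccc1.[Br-]
Why: Acid-mediated allylic substitution with transposition should work because ionisation of the tertiary allylic alcohol gives a delocalised cation that PPh3 captures at the unhindered primary terminus, and the buffered acid is expected to leave the ring double bond and C6' in place.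

Step 11
Reactants: 18 [(2E,4E)-3-methyl-5-[(1R)-2,6,6-trimethylcyclohex-2-en-1-yl]penta-2,4-dien-1-yl]triphenylphosphonium bromide; 19 (2E,4E,6E)-2,7-dimethylocta-2,4,6-trienedial
Product: 20 (2E,4E,6E,8E,10E,12E)-2,7,11-trimethyl-13-[(1R)-2,6,6-trimethylcyclohex-2-en-1-yl]trideca-2,4,6,8,10,12-hexaenal
Conditions: 19 (3 equiv), NaOMe, CH2Cl2/MeOH, 0 °C → rt; then heptane, 90 °C
Reagents that add atoms: none
Why: Wittig olefination of the semistabilised ylide with an excess of the symmetrical dialdehyde should give the mono-olefination product, and warming equilibrates the new 11',12' double bond to E.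

Step 12
Reactants: 20 (2E,4E,6E,8E,10E,12E)-2,7,11-trimethyl-13-[(1R)-2,6,6-trimethylcyclohex-2-en-1-yl]trideca-2,4,6,8,10,12-hexaenal
Product: 21 (2E,4E,6E,8E,10E,12E)-2,7,11-trimethyl-13-[(1R)-2,6,6-trimethylcyclohex-2-en-1-yl]trideca-2,4,6,8,10,12-hexaen-1-ol
Conditions: NaBH4, MeOH/THF, 0 °C
Reagents that add atoms: none
Why: Borohydride reduction should be chemoselective for the aldehyde carbonyl (1,2-reduction) and leave the polyene untouched.

Step 13
Reactants: 21 (2E,4E,6E,8E,10E,12E)-2,7,11-trimethyl-13-[(1R)-2,6,6-trimethylcyclohex-2-en-1-yl]trideca-2,4,6,8,10,12-hexaen-1-ol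
Product: 22 triphenyl[(2E,4E,6E,8E,10E,12E)-2,7,11-trimethyl-13-[(1R)-2,6,6-trimethylcyclohex-2-en-1-yl]trideca-2,4,6,8,10,12-hexaen-1-yl]phosphonium bromide
Conditions: PPh3·HBr, MeOH/CH2Cl2, 0 °C → rt
Reagents that add atoms: triphenylphosphine hydrobromide, [PH+](c1ccccc1)(c1ccccc1)c1ccccc1.[Br-]
Why: The same acid-mediated phosphonium salt formation as in step 10 should apply, the polyenyl cation being captured by PPh3 at its primary terminus.

Step 14
Reactants: 22 triphenyl[(2E,4E,6E,8E,10E,12E)-2,7,11-trimethyl-13-[(1R)-2,6,6-trimethylcyclohex-2-en-1-yl]trideca-2,4,6,8,10,12-hexaen-1-yl]phosphonium bromide; 15 (2E,4E)-3-methyl-5-[(1S,6R)-2,2,6-trimethyl-7-oxabicyclo[4.1.0]heptan-1-yl]penta-2,4-dienal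
Product: 23 (5R,6S,6'R)-5,6-epoxy-5,6-dihydro-β,ε-carotene
Conditions: NaOMe, CH2Cl2/MeOH, −10 °C → rt; then heptane/EtOAc, 70 °C, dark, argon; chromatography on Et3N-deactivated silica
Reagents that add atoms: none
Why: Wittig olefination should join C11 to C12 under a mild alkoxide base that the epoxy aldehyde tolerates, the stereocenters are remote from the reacting centres, and thermal equilibration of the hindered Z isomers should give the all-E polyene.

**Compound list**

1 | triethyl 2-chloro-2-phosphonoacetate | CCOC(=O)C(Cl)P(=O)(OCC)OCC | starting material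
2 | (+)-8-phenylmenthol, (1S,2R,5S)-5-methyl-2-(2-phenylpropan-2-yl)cyclohexan-1-ol | O[C@H]1C[C@@H](C)CC[C@@H]1C(C)(C)c1ccccc1 | starting material
3 | (1S,2R,5S)-5-methyl-2-(2-phenylpropan-2-yl)cyclohexyl 2-chloro-2-(diethoxyphosphoryl)acetate (both epimers at the CHCl carbon) | CCOP(=O)(OCC)C(Cl)C(=O)O[C@H]1C[C@@H](C)CC[C@@H]1C(C)(C)c1ccccc1 | intermediate
4 | acetone | CC(C)=O | starting material
5 | (1S,2R,5S)-5-methyl-2-(2-phenylpropan-2-yl)cyclohexyl 2-chloro-3-methylbut-2-enoate | CC(C)=C(Cl)C(=O)O[C@H]1C[C@@H](C)CC[C@@H]1C(C)(C)c1ccccc1 | intermediate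
6 | 1-methylcyclobutan-1-ol | CC1(O)CCC1 | starting material
7 | (1S,2R,5S)-5-methyl-2-(2-phenylpropan-2-yl)cyclohexyl 2-chloro-3,3-dimethyl-7-oxooctanoate (both epimers at C2; present as its enolate) | CC(=O)CCCC(C)(C)C(Cl)C(=O)O[C@H]1C[C@@H](C)CC[C@@H]1C(C)(C)c1ccccc1 | intermediate (not isolated)
8 | (1S,2R,5S)-5-methyl-2-(2-phenylpropan-2-yl)cyclohexyl (1R,2R)-1-chloro-2-hydroxy-2,6,6-trimethylcyclohexane-1-carboxylate (O and Cl trans; present as its alkoxide) | O=C(O[C@H]1C[C@@H](C)CC[C@@H]1C(C)(C)c1ccccc1)[C@]1(Cl)[C@](C)(O)CCCC1(C)C | intermediate (not isolated)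
9 | (1S,2R,5S)-5-methyl-2-(2-phenylpropan-2-yl)cyclohexyl (1S,6R)-2,2,6-trimethyl-7-oxabicyclo[4.1.0]heptane-1-carboxylate | O=C(O[C@H]1C[C@@H](C)CC[C@@H]1C(C)(C)c1ccccc1)[C@@]12O[C@]1(C)CCCC2(C)C | intermediate
10 | [(1R,6R)-2,2,6-trimethyl-7-oxabicyclo[4.1.0]heptan-1-yl]methanol | OC[C@@]12O[C@]1(C)CCCC2(C)C | intermediate
11 | (1S,6R)-2,2,6-trimethyl-7-oxabicyclo[4.1.0]heptane-1-carbaldehyde | O=C[C@@]12O[C@]1(C)CCCC2(C)C | intermediate
12 | ethyl (2E)-4-(diethoxyphosphoryl)-3-methylbut-2-enoate | CCOC(=O)/C=C(\C)CP(=O)(OCC)OCC | starting material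
13 | ethyl (2E,4E)-3-methyl-5-[(1S,6R)-2,2,6-trimethyl-7-oxabicyclo[4.1.0]heptan-1-yl]penta-2,4-dienoate | CCOC(=O)/C=C(C)/C=C/[C@@]12O[C@]1(C)CCCC2(C)C | intermediate
14 | (2E,4E)-3-methyl-5-[(1S,6R)-2,2,6-trimethyl-7-oxabicyclo[4.1.0]heptan-1-yl]penta-2,4-dien-1-ol | OC/C=C(C)/C=C/[C@@]12O[C@]1(C)CCCC2(C)C | intermediate
15 | (2E,4E)-3-methyl-5-[(1S,6R)-2,2,6-trimethyl-7-oxabicyclo[4.1.0]heptan-1-yl]penta-2,4-dienal | O=C/C=C(C)/C=C/[C@@]12O[C@]1(C)CCCC2(C)C | intermediate
16 | (R)-α-ionone, (3E)-4-[(1R)-2,6,6-trimethylcyclohex-2-en-1-yl]but-3-en-2-one | CC1=CCCC(C)(C)[C@H]1/C=C/C(C)=O | starting material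
17 | (1E)-3-methyl-1-[(1R)-2,6,6-trimethylcyclohex-2-en-1-yl]penta-1,4-dien-3-ol (both epimers at C3) | CC1=CCCC(C)(C)[C@H]1/C=C/C(C)(O)C=C | intermediate
18 | [(2E,4E)-3-methyl-5-[(1R)-2,6,6-trimethylcyclohex-2-en-1-yl]penta-2,4-dien-1-yl]triphenylphosphonium bromide | CC1=CCCC(C)(C)[C@H]1/C=C/C(C)=C/C[P+](c1ccccc1)(c1ccccc1)c1ccccc1.[Br-] | intermediate
19 | (2E,4E,6E)-2,7-dimethylocta-2,4,6-trienedial | O=C/C(C)=C/C=C/C=C(C)/C=O | starting material
20 | (2E,4E,6E,8E,10E,12E)-2,7,11-trimethyl-13-[(1R)-2,6,6-trimethylcyclohex-2-en-1-yl]trideca-2,4,6,8,10,12-hexaenal | CC1=CCCC(C)(C)[C@H]1/C=C/C(C)=C/C=C/C(C)=C/C=C/C=C(C)/C=O | intermediate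
21 | (2E,4E,6E,8E,10E,12E)-2,7,11-trimethyl-13-[(1R)-2,6,6-trimethylcyclohex-2-en-1-yl]trideca-2,4,6,8,10,12-hexaen-1-ol | CC1=CCCC(C)(C)[C@H]1/C=C/C(C)=C/C=C/C(C)=C/C=C/C=C(C)/CO | intermediate
22 | triphenyl[(2E,4E,6E,8E,10E,12E)-2,7,11-trimethyl-13-[(1R)-2,6,6-trimethylcyclohex-2-en-1-yl]trideca-2,4,6,8,10,12-hexaen-1-yl]phosphonium bromide | CC1=CCCC(C)(C)[C@H]1/C=C/C(C)=C/C=C/C(C)=C/C=C/C=C(C)/C[P+](c1ccccc1)(c1ccccc1)c1ccccc1.[Br-] | intermediate
23 | (5R,6S,6'R)-5,6-epoxy-5,6-dihydro-β,ε-carotene | CC1=CCCC(C)(C)[C@H]1/C=C/C(C)=C/C=C/C(C)=C/C=C/C=C(C)/C=C/C=C(C)/C=C/[C@@]12O[C@]1(C)CCCC2(C)C | target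

**Summary**

Total step count: 14. Longest linear sequence: 9 steps (steps 1–8 and 14); the ε-branch is steps 9–13.

**Steps most likely to fail**

Step 3 (Proposed new method). Addition of the primary radical to the fully substituted β-carbon of 5 may be slower than hydrogen abstraction or than reductive loss of chloride from 5 by the excited sensitiser. The facial selectivity of the ring closure may also be lower than the model predicts. The fallback sets out from 5 and uses known polar chemistry. The organocopper reagent is made from [3-(2-methyl-1,3-dioxolan-2-yl)propyl]magnesium bromide and CuBr·SMe2. Its conjugate addition to 5 with Me3SiCl (THF, −78 → −20 °C), followed by hydrolysis of the silyl ketene acetal, should give (+)-8-phenylmenthyl 2-chloro-3,3-dimethyl-6-(2-methyl-1,3-dioxolan-2-yl)hexanoate F1. Pyridinium p-toluenesulfonate in wet acetone then releases the ketone 7, which is isolated here. t-BuOK in THF effects the intramolecular Darzens reaction through 8, and the route is rejoined at 9.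

Step 13. Under HBr the trisubstituted ring double bond may migrate into conjugation with loss of the C6' stereocenter, or the long polyenyl cation may decompose before it is captured. The fallback sets out from 21 and avoids acid. Mitsunobu thioetherification with 1-phenyl-1H-tetrazole-5-thiol (PPh3, diisopropyl azodicarboxylate, THF, 0 °C) should give the C25 tetrazolyl sulfide F2. Oxidation with H2O2 and (NH4)6Mo7O24 in EtOH gives the C25 tetrazolyl sulfone F3. Julia–Kocienski olefination of F3 with 15 (KN(SiMe3)2, THF, −78 °C → rt) comes back to the route at 23.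

Step 14. The selectivity for E at the new C11=C12 bond may be poor, and the heating needed to equilibrate it may rearrange the 5,6-epoxide to the 5,8-furanoid oxide. The fallback sets out from 21. Appel bromination (CBr4, PPh3, 2,6-lutidine, CH2Cl2, −20 °C) should give the C25 allylic bromide F4. Michaelis–Becker reaction with NaP(O)(OEt)2 in THF gives the C25 diethyl phosphonate F5. E-selective Horner–Wadsworth–Emmons olefination of F5 with 15 (NaH, THF, 0 °C) needs no thermal equilibration and comes back to the route at 23.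

Further compounds
F1 | step 3 | (1S,2R,5S)-5-methyl-2-(2-phenylpropan-2-yl)cyclohexyl 2-chloro-3,3-dimethyl-6-(2-methyl-1,3-dioxolan-2-yl)hexanoate (both epimers at C2) | CC1(CCCC(C)(C)C(Cl)C(=O)O[C@H]2C[C@@H](C)CC[C@@H]2C(C)(C)c2ccccc2)OCCO1
F2 | step 13 | 1-phenyl-5-{[(2E,4E,6E,8E,10E,12E)-2,7,11-trimethyl-13-[(1R)-2,6,6-trimethylcyclohex-2-en-1-yl]trideca-2,4,6,8,10,12-hexaen-1-yl]sulfanyl}-1H-tetrazole | CC1=CCCC(C)(C)[C@H]1/C=C/C(C)=C/C=C/C(C)=C/C=C/C=C(C)/CSc1nnnn1-c1ccccc1
F3 | step 13 | 1-phenyl-5-{[(2E,4E,6E,8E,10E,12E)-2,7,11-trimethyl-13-[(1R)-2,6,6-trimethylcyclohex-2-en-1-yl]trideca-2,4,6,8,10,12-hexaen-1-yl]sulfonyl}-1H-tetrazole | CC1=CCCC(C)(C)[C@H]1/C=C/C(C)=C/C=C/C(C)=C/C=C/C=C(C)/CS(=O)(=O)c1nnnn1-c1ccccc1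
F4 | step 14 | (1R)-1-[(1E,3E,5E,7E,9E,11E)-13-bromo-3,7,12-trimethyltrideca-1,3,5,7,9,11-hexaen-1-yl]-2,6,6-trimethylcyclohex-2-ene | CC1=CCCC(C)(C)[C@H]1/C=C/C(C)=C/C=C/C(C)=C/C=C/C=C(C)/CBr
F5 | step 14 | diethyl [(2E,4E,6E,8E,10E,12E)-2,7,11-trimethyl-13-[(1R)-2,6,6-trimethylcyclohex-2-en-1-yl]trideca-2,4,6,8,10,12-hexaen-1-yl]phosphonate | CC1=CCCC(C)(C)[C@H]1/C=C/C(C)=C/C=C/C(C)=C/C=C/C=C(C)/CP(=O)(OCC)OCC
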